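The easy step is to lay the readings of the runs side by side, and two chemists do it differently.

| setting | oak | ash | alder | birch | maple |
|---|---|---|---|---|---|
| E | 0.400 M | 0.200 M | 0.400 M | 1.20 M | 0.400 M |
| L | 0.0200 M | 0.0200 M | 0.0100 M | 0.0200 M | 0.0200 M |
| time |  |  |  |  | 72 min |

- oak run (time / min: [J] / M): 5.8: 0.0493; 12: 0.0946; 17: 0.1302; 23: 0.1659; 29: 0.1999
- ash run (time / min: [J] / M): 5.8: 0.0319; 12: 0.0570; 17: 0.0774; 23: 0.0975; 29: 0.1154
- alder run (time / min: [J] / M): 5.8: 0.0360; 12: 0.0686; 17: 0.0917; 23: 0.1190; 29: 0.1441
- birch run (time / min: [J] / M): 5.8: 0.0988; 12: 0.1953; 17: 0.2668; 23: 0.3460; 29: 0.4161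

(readings scatter by 0.001 M)

1. how the opening rate goes with [L] round the charge of the oak run: the exponent of the rate at two percent of E gone to J
2. how the opening rate goes with [E] round the charge of the oak run: the exponent of the rate at two percent of E gone to J (one fixed amount of J, the same in the runs compared)
3. J in the maple run at 72 min, as a share of the E charged

- Overall: E -> J, with L as catalyst.
- Constant volume, constant temperature.
- Readings of a species count what is bound in complexes too.
- An order is taken over about fifteen percent of the charge, up and down.

The first chemist compares charges. At 5.8 min the oak run holds 1.55 times the J of the ash run on twice the [E], so she reads an order in [E] of 0.628. Oak against alder at 29 min gives an order in [L] of 0.472. Both are J at equal times, not rates at equal J, so they are rough readings. She then runs her [E] order down oak's curve from its last reading and puts the maple run at 89.3%.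

The second chemist reads one flask against itself, since the maple run has the charge of the oak run. Oak's clock stands at 0.0239 min⁻¹: this is an apparent pseudo-first-order constant, the ln of [E] charged over [E] left, divided by the time. At 5.8 min the same clock reads 0.0227 min⁻¹, so it holds nearly steady along the oak run. Carried to 72 min, it gives 82.1% for the maple run, lower than her figure.

I keep her orders for the opening and his clock for the maple run, since the clock was measured on that very charge.

The forecast gives 0.48, 0.61 and 83%, its own figure on his side, with the rate sagging through “slow catalyst loss or mild inhibition”.

The simulation gives 0.54, 0.69 and 84.5%, and the clock's share lies closer than the carried order's.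

    2 L ⇌ L2, settled at all times (921.0 L mol⁻¹)
    L + E → J + L (14.34 L mol⁻¹ min⁻¹)
    2 E ⇌ E2, settled at all times (2.260 L mol⁻¹)
    L + J ⇌ LJ, settled at all times (6.290 L mol⁻¹)

The maple share corresponds to a clock of 0.0259 min⁻¹, faster than oak's 0.0239 min⁻¹. The parking of two E as E2 holds the maple run down: with it removed, the maple run reaches 93.5% instead of 84.5%, and the order in [E] goes from 0.69 to 1.0. Between charges her order lands nearer than his clock, as the ash run shows. Oak's clock puts the ash run's quarter at 12.0 min, her order scales oak's 12.5 min to 9.69 min, and the ash run stands at 10.2 min.

The earlier runs and the new flask stem from a simulated flask on assumed constants; noise was put on by code.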